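**Strategy.** The furofuran (3,7-dioxabicyclo[3.3.0]octane; bridgeheads C1/C5, C2 bears ArB, C6 bears ArC) is opened at C4–C5. C4, the methylene on O3, is a formaldehyde-level carbon, and C5 is α to C6, which is carried as a γ-lactone carbonyl. The precursor is therefore a β-substituted γ-butyrolactone whose benzylic C2–OH (set together with C1 by an Evans succinate aldol) is a MOM ether. One operation (in situ silyl ketene acetal, MOM ionisation) joins C4 to C5 and fixes C5 through the enforced cis ring fusion. Aryllithium addition of the cis-dihydrobenzofuran unit, SN1 ring closure, then a late Evans aldol and oxidation complete the target.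

Key step: step 14

Remark (labels): ArA = 4-hydroxy-3-methoxybenzoyl ring; ArB = central guaiacyl ring; ArC/ArD = benzo ring and 2-aryl ring of the dihydrobenzofuran. Furofuran numbering: C1(H)–C2(H)(ArB)–O3–C4H2–C5(H)–C6(H)(ArC)–O7–C8H2–C1.
Remark (assumption): 3-allyl-4-hydroxy-5-methoxybenzaldehyde (14) is taken as a catalogue compound.
Remark (assumption): Rh2(R-PTTL)4 is assumed to give the (2S,3R)-cis ester 8; if its sense of induction is the opposite, Rh2(S-PTTL)4 is used.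
Remark (stereochemistry): the target SMILES specifies a cis-2-aryl-3-(hydroxymethyl)dihydrobenzofuran (2S,3S), and the route is built for that.

**Dihydrobenzofuran fragment (ArC/ArD)**

Step 1
Reactants: 1 vanillin
Product: 2 3-methoxy-4-(triisopropylsilyloxy)benzaldehyde
Conditions: TIPSCl, imidazole, DMF, rt
Reagents that add atoms: triisopropylsilyl chloride, CC(C)[Si](Cl)(C(C)C)C(C)C
Why: Standard phenol silylation; aryl TIPS ethers should survive the hydride, organolithium and Lewis-acid steps and leave with buffered fluoride.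

Step 2
Reactants: 2 3-methoxy-4-(triisopropylsilyloxy)benzaldehyde
Product: 3 [3-methoxy-4-(triisopropylsilyloxy)phenyl]methanol
Conditions: NaBH4, MeOH, 0 °C
Reagents that add atoms: none
Why: Borohydride reduction of an aryl aldehyde to the benzylic alcohol with the silyl ether untouched.

Step 3
Reactants: 4 4-bromo-2-methoxyphenol
Product: 5 4-bromo-2-iodo-6-methoxyphenol
Conditions: NIS, TsOH·H2O (cat.), MeCN, rt
Reagents that add atoms: N-iodosuccinimide, O=C1CCC(=O)N1I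
Why: Electrophilic aromatic iodination directed by the hydroxyl to its only free ortho position, the para position being blocked by bromine.

Step 4
Reactants: 5 4-bromo-2-iodo-6-methoxyphenol; 3 [3-methoxy-4-(triisopropylsilyloxy)phenyl]methanol
Product: 6 5-bromo-1-iodo-3-methoxy-2-{[3-methoxy-4-(triisopropylsilyloxy)benzyl]oxy}benzene
Conditions: PPh3, DIAD, THF, 0 °C → rt
Reagents that add atoms: none
Why: Mitsunobu etherification of an acidic halophenol with a primary benzylic alcohol, which avoids the labile p-silyloxybenzyl halide.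

Step 5
Reactants: 6 5-bromo-1-iodo-3-methoxy-2-{[3-methoxy-4-(triisopropylsilyloxy)benzyl]oxy}benzene
Product: 7 methyl 2-diazo-2-(5-bromo-3-methoxy-2-{[3-methoxy-4-(triisopropylsilyloxy)benzyl]oxy}phenyl)acetate
Conditions: methyl diazoacetate, Pd(PPh3)4 (5 mol%), Ag2CO3 (0.5 equiv), Et3N, toluene, rt
Reagents that add atoms: methyl diazoacetate, COC(=O)C=[N+]=[N-]
Why: Pd-catalysed cross-coupling of an aryl iodide with the C–H bond of a diazoacetate with retention of the diazo group; the C–I bond should react at room temperature and the C–Br bond should not.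

Step 6
Reactants: 7 methyl 2-diazo-2-(5-bromo-3-methoxy-2-{[3-methoxy-4-(triisopropylsilyloxy)benzyl]oxy}phenyl)acetate
Product: 8 methyl (2S,3R)-5-bromo-7-methoxy-2-[3-methoxy-4-(triisopropylsilyloxy)phenyl]-2,3-dihydrobenzofuran-3-carboxylate (cis)
Conditions: Rh2(R-PTTL)4 (1 mol%), toluene, −60 °C
Reagents that add atoms: none
Why: Rh(II)-carbenoid intramolecular 1,5 C–H insertion into the benzylic ether C–H bond; the chiral carboxylate catalyst should set C2 and C3 together and give the kinetic cis-dihydrobenzofuran.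

Step 7
Reactants: 8 methyl (2S,3R)-5-bromo-7-methoxy-2-[3-methoxy-4-(triisopropylsilyloxy)phenyl]-2,3-dihydrobenzofuran-3-carboxylate
Product: 9 [(2S,3S)-5-bromo-7-methoxy-2-[3-methoxy-4-(triisopropylsilyloxy)phenyl]-2,3-dihydrobenzofuran-3-yl]methanol (cis)
Conditions: DIBAL-H (2.5 equiv), CH2Cl2, −78 °C; Rochelle salt work-up
Reagents that add atoms: none
Why: Ester reduction with an aluminium hydride at low temperature and without base, so the epimerisable cis C3 centre should be kept.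

Step 8
Reactants: 9 [(2S,3S)-5-bromo-7-methoxy-2-[3-methoxy-4-(triisopropylsilyloxy)phenyl]-2,3-dihydrobenzofuran-3-yl]methanol
Product: 10 (2S,3S)-5-bromo-3-[(tert-butyldimethylsilyloxy)methyl]-7-methoxy-2-[3-methoxy-4-(triisopropylsilyloxy)phenyl]-2,3-dihydrobenzofuran
Conditions: TBSCl, imidazole, DMF, rt
Reagents that add atoms: tert-butyldimethylsilyl chloride, CC(C)(C)[Si](C)(C)Cl
Why: Silylation of the primary alcohol, needed so that the later bromine–lithium exchange and acylation steps meet no free hydroxyl.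

**Furofuran core**

Step 9
Reactants: 11 (S)-4-benzyl-2-oxazolidinone; 12 methyl 4-chloro-4-oxobutanoate
Product: 13 methyl 4-[(S)-4-benzyl-2-oxooxazolidin-3-yl]-4-oxobutanoate
Conditions: Et3N, DMAP (cat.), CH2Cl2, 0 °C → rt
Reagents that add atoms: none
Why: DMAP-catalysed N-acylation of the oxazolidinone with an acid chloride.

Step 10
Reactants: 14 3-allyl-4-hydroxy-5-methoxybenzaldehyde
Product: 15 3-allyl-5-methoxy-4-(triisopropylsilyloxy)benzaldehyde
Conditions: TIPSOTf, 2,6-lutidine, CH2Cl2, 0 °C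
Reagents that add atoms: triisopropylsilyl triflate, CC(C)[Si](C(C)C)(C(C)C)OS(=O)(=O)C(F)(F)F
Why: Silylation of the doubly ortho-substituted phenol with the more reactive silyl triflate.

Step 11
Reactants: 13 methyl 4-[(S)-4-benzyl-2-oxooxazolidin-3-yl]-4-oxobutanoate; 15 3-allyl-5-methoxy-4-(triisopropylsilyloxy)benzaldehyde
Product: 17 methyl (3S,4S)-3-[(S)-4-benzyl-2-oxooxazolidine-3-carbonyl]-4-hydroxy-4-[3-allyl-5-methoxy-4-(triisopropylsilyloxy)phenyl]butanoate, via boron enolate 16 (not isolated)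
Conditions: Bu2BOTf, iPr2NEt, CH2Cl2, −78 → 0 °C; then 15, −78 → 0 °C; pH 7 buffer, MeOH, H2O2
Reagents that add atoms: none
Why: Evans syn aldol through the Z boron enolate and a Zimmerman–Traxler transition state; the (S)-benzyl auxiliary should set furofuran C1 and C2 together, and soft enolisation is specific for the imide over the methyl ester.

Step 12
Reactants: 17 methyl (3S,4S)-3-[(S)-4-benzyl-2-oxooxazolidine-3-carbonyl]-4-hydroxy-4-[3-allyl-5-methoxy-4-(triisopropylsilyloxy)phenyl]butanoate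
Product: 18 methyl (3S,4S)-3-[(S)-4-benzyl-2-oxooxazolidine-3-carbonyl]-4-(methoxymethoxy)-4-[3-allyl-5-methoxy-4-(triisopropylsilyloxy)phenyl]butanoate
Conditions: MOMCl, iPr2NEt, Bu4NI (cat.), CH2Cl2, 0 °C → rt
Reagents that add atoms: chloromethyl methyl ether, COCCl
Why: O-alkylation with a chloromethyl ether (MOM ether formation), which blocks lactonisation through O3 and installs the carbon that becomes C4.

Step 13
Reactants: 18 methyl (3S,4S)-3-[(S)-4-benzyl-2-oxooxazolidine-3-carbonyl]-4-(methoxymethoxy)-4-[3-allyl-5-methoxy-4-(triisopropylsilyloxy)phenyl]butanoate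
Product: 20 (4R)-4-{(S)-[3-allyl-5-methoxy-4-(triisopropylsilyloxy)phenyl](methoxymethoxy)methyl}dihydrofuran-2(3H)-one, via hydroxy ester 19 (not isolated)
Conditions: NaBH4, THF–H2O, 0 °C → rt; then PPTS (cat.), toluene, 50 °C
Reagents that add atoms: none
Why: Borohydride cleavage of the N-acyloxazolidinone to the primary alcohol (C8–OH) in the presence of the ester, then lactonisation onto the methyl ester; the γ-lactone has C6 as carbonyl and no stereocentre is touched.

Step 14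
Reactants: 20 (4R)-4-{(S)-[3-allyl-5-methoxy-4-(triisopropylsilyloxy)phenyl](methoxymethoxy)methyl}dihydrofuran-2(3H)-one
Product: 23 (1R,2S,5R)-2-[3-allyl-5-methoxy-4-(triisopropylsilyloxy)phenyl]-3,7-dioxabicyclo[3.3.0]octan-6-one (cis-fused), via silyl ketene acetal 21 (not isolated), via oxocarbenium triflate 22 (not isolated)
Conditions: TMSOTf (2.5 equiv), iPr2NEt (1.5 equiv), CH2Cl2, −78 → −20 °C; aq. NaHCO3
Reagents that add atoms: none
Why: TMSOTf/iPr2NEt first converts the lactone into its silyl ketene acetal by soft enolisation; TMSOTf then ionises the MOM ether at the methoxy oxygen with loss of MeOSiMe3 to the alkoxymethyl oxocarbenium ion (O3=C4H2+), whose carbon is attacked by the nucleophilic C5, and loss of the silyl group returns the lactone. The closest known reaction type is the Mukaiyama-type addition of silyl ketene acetals to acetals run as a one-pot enol silane formation/addition with TMSOTf and an amine, together with the closure of a tetrahydrofuran onto an enol ether by an O-tethered oxocarbenium ion. Ring A (C2–O3–C4–C5–C1) closes as a five-membered ring, exo for the ketene acetal C5=C6 bond and endo for the O3=C4 oxocarbenium bond. The only new stereocentre, C5, is controlled by C1: the short C1–C2–O3 tether can reach only the face of the lactone ring on which it sits, so the cis-fused bicycle (C5 R) is the sole attainable product. The step needs ionisation of the MeO–CH2 bond rather than the benzylic C2–O bond, and C- rather than O-alkylation; the first should be secured by silyl coordination to the less hindered methoxy oxygen at low temperature, the second by ring size, and the ketene acetal is a far better nucleophile than the arene or the allyl group.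

Step 15
Reactants: 10 (2S,3S)-5-bromo-3-[(tert-butyldimethylsilyloxy)methyl]-7-methoxy-2-[3-methoxy-4-(triisopropylsilyloxy)phenyl]-2,3-dihydrobenzofuran; 23 (1R,2S,5R)-2-[3-allyl-5-methoxy-4-(triisopropylsilyloxy)phenyl]-3,7-dioxabicyclo[3.3.0]octan-6-one
Product: 26 [(2S,3R,4R)-2-[3-allyl-5-methoxy-4-(triisopropylsilyloxy)phenyl]-4-[hydroxy(ArC)methyl]tetrahydrofuran-3-yl]methanol (carbinol epimers; ArC = dihydrobenzofuran-5-yl unit of 10), via aryllithium 24 (not isolated), via hydroxy ketone 25 (not isolated)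
Conditions: 10, n-BuLi, THF, −78 °C; then 23, −78 °C; AcOH (1 equiv), MeOH, NaBH4, −40 → 0 °C
Reagents that add atoms: none
Why: Bromine–lithium exchange and addition of the aryllithium to the lactone carbonyl should stop at the hemiketal stage, and borohydride reduction of the derived hydroxy ketone after a buffered quench (to protect C5) gives the 1,4-diol; the carbinol configuration is irrelevant for step 16.

Step 16
Reactants: 26 [(2S,3R,4R)-2-[3-allyl-5-methoxy-4-(triisopropylsilyloxy)phenyl]-4-[hydroxy(ArC)methyl]tetrahydrofuran-3-yl]methanol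
Product: 27 (1R,2S,5R,6S)-2-[3-allyl-5-methoxy-4-(triisopropylsilyloxy)phenyl]-6-(ArC)-3,7-dioxabicyclo[3.3.0]octane (both aryl groups exo)
Conditions: CSA (10 mol%), 4 Å MS, CH2Cl2, 0 °C
Reagents that add atoms: none
Why: Acid-catalysed SN1 cycloetherification: the p-alkoxybenzylic alcohol ionises to a quinone-methide-type cation that the C8 hydroxyl captures in a 5-exo closure, and the aryl group should take the convex (exo) position trans to C4, which sets C6 as S from either carbinol epimer.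

**Side chain and end game**

Step 17
Reactants: 27 (1R,2S,5R,6S)-2-[3-allyl-5-methoxy-4-(triisopropylsilyloxy)phenyl]-6-(ArC)-3,7-dioxabicyclo[3.3.0]octane
Product: 29 arylacetaldehyde (allyl group of 27 cut to CH2CHO), via vicinal diol 28 (not isolated)
Conditions: OsO4 (2 mol%), NaIO4, 2,6-lutidine, dioxane–H2O, rt
Reagents that add atoms: osmium tetroxide, O=[Os](=O)(=O)=O (catalytic oxygen carrier); sodium periodate, [Na+].[O-][I](=O)(=O)=O
Why: Lemieux–Johnson oxidative cleavage of the only alkene in the molecule.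

Step 18
Reactants: 29 arylacetaldehyde
Product: 30 arylacetic acid (CH2CO2H on ArB)
Conditions: NaClO2, NaH2PO4, 2-methyl-2-butene, t-BuOH–H2O, 0 °C → rt
Reagents that add atoms: sodium chlorite, [Na+].[O-]Cl=O
Why: Pinnick oxidation under mildly acidic buffered conditions, with the alkene scavenger protecting the electron-rich rings from hypochlorite.

Step 19
Reactants: 30 arylacetic acid; 31 (R)-4-benzyl-2-oxazolidinone
Product: 33 (R)-4-benzyl-3-(arylacetyl)oxazolidin-2-one, via mixed pivalic anhydride 32 (not isolated)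
Conditions: PivCl, Et3N, THF, −20 °C; then 31, LiCl, rt
Reagents that add atoms: none
Why: One-pot mixed-anhydride N-acylation of the oxazolidinone promoted by LiCl.

Step 20
Reactants: 33 (R)-4-benzyl-3-(arylacetyl)oxazolidin-2-one; 2 3-methoxy-4-(triisopropylsilyloxy)benzaldehyde
Product: 35 (R)-4-benzyl-3-[(2R,3R)-2-aryl-3-hydroxy-3-[3-methoxy-4-(triisopropylsilyloxy)phenyl]propanoyl]oxazolidin-2-one, via boron enolate 34 (not isolated)
Conditions: Bu2BOTf, iPr2NEt, CH2Cl2, −78 → 0 °C; then 2, −78 → 0 °C; pH 7 buffer, MeOH, H2O2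
Reagents that add atoms: none
Why: Evans syn aldol of an arylacetyl imide; the (R)-benzyl auxiliary should set the α-aryl carbon (R in the imide, S in the final ketone), and the carbinol centre is destroyed later.

Step 21
Reactants: 35 (R)-4-benzyl-3-[(2R,3R)-2-aryl-3-hydroxy-3-[3-methoxy-4-(triisopropylsilyloxy)phenyl]propanoyl]oxazolidin-2-one
Product: 36 (1R,2S)-2-aryl-1-[3-methoxy-4-(triisopropylsilyloxy)phenyl]propane-1,3-diol
Conditions: NaBH4, THF–H2O, 0 °C → rt
Reagents that add atoms: none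
Why: Borohydride reductive removal of the auxiliary to the primary alcohol under conditions mild enough to limit retro-aldol cleavage.

Step 22
Reactants: 36 (1R,2S)-2-aryl-1-[3-methoxy-4-(triisopropylsilyloxy)phenyl]propane-1,3-diol
Product: 37 (S)-2-aryl-3-hydroxy-1-[3-methoxy-4-(triisopropylsilyloxy)phenyl]propan-1-one (fully silylated target)
Conditions: MnO2 (activated, excess), CH2Cl2, rt
Reagents that add atoms: none
Why: Manganese dioxide oxidises benzylic alcohols in preference to saturated primary alcohols, and the neutral heterogeneous conditions should keep the labile α-aryl stereocentre.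

Step 23
Reactants: 37 (S)-2-aryl-3-hydroxy-1-[3-methoxy-4-(triisopropylsilyloxy)phenyl]propan-1-one
Product: 38 CNP0174045.1
Conditions: TBAF, AcOH (1:1), THF, 0 °C → rt
Reagents that add atoms: none
Why: Buffered fluoride desilylation of three aryl TIPS ethers and one primary TBS ether; acetic acid keeps the phenols protonated, so the ketone α-centre should not epimerise and the cis-dihydrobenzofuran should not open through a quinone methide.

**Compound list**

1 | vanillin | COc1cc(C=O)ccc1O | starting material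
2 | 3-methoxy-4-(triisopropylsilyloxy)benzaldehyde | COc1cc(C=O)ccc1O[Si](C(C)C)(C(C)C)C(C)C | intermediate
3 | [3-methoxy-4-(triisopropylsilyloxy)phenyl]methanol | COc1cc(CO)ccc1O[Si](C(C)C)(C(C)C)C(C)C | intermediate
4 | 4-bromo-2-methoxyphenol | COc1cc(Br)ccc1O | starting material
5 | 4-bromo-2-iodo-6-methoxyphenol | COc1cc(Br)cc(I)c1O | intermediate
6 | 5-bromo-1-iodo-3-methoxy-2-{[3-methoxy-4-(triisopropylsilyloxy)benzyl]oxy}benzene | COc1cc(Br)cc(I)c1OCc1ccc(O[Si](C(C)C)(C(C)C)C(C)C)c(OC)c1 | intermediate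
7 | methyl 2-diazo-2-(5-bromo-3-methoxy-2-{[3-methoxy-4-(triisopropylsilyloxy)benzyl]oxy}phenyl)acetate | COC(=O)C(=[N+]=[N-])c1cc(Br)cc(OC)c1OCc1ccc(O[Si](C(C)C)(C(C)C)C(C)C)c(OC)c1 | intermediate
8 | methyl (2S,3R)-5-bromo-7-methoxy-2-[3-methoxy-4-(triisopropylsilyloxy)phenyl]-2,3-dihydrobenzofuran-3-carboxylate (cis) | Brc1cc(OC)c2c(c1)[C@@H](C(=O)OC)[C@@H](c1ccc(O[Si](C(C)C)(C(C)C)C(C)C)c(OC)c1)O2 | intermediate
9 | [(2S,3S)-5-bromo-7-methoxy-2-[3-methoxy-4-(triisopropylsilyloxy)phenyl]-2,3-dihydrobenzofuran-3-yl]methanol (cis) | Brc1cc(OC)c2c(c1)[C@@H](CO)[C@@H](c1ccc(O[Si](C(C)C)(C(C)C)C(C)C)c(OC)c1)O2 | intermediate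
10 | (2S,3S)-5-bromo-3-[(tert-butyldimethylsilyloxy)methyl]-7-methoxy-2-[3-methoxy-4-(triisopropylsilyloxy)phenyl]-2,3-dihydrobenzofuran | Brc1cc(OC)c2c(c1)[C@@H](CO[Si](C)(C)C(C)(C)C)[C@@H](c1ccc(O[Si](C(C)C)(C(C)C)C(C)C)c(OC)c1)O2 | intermediate
11 | (S)-4-benzyl-2-oxazolidinone | O=C1N[C@@H](Cc2ccccc2)CO1 | starting material
12 | methyl 4-chloro-4-oxobutanoate | COC(=O)CCC(Cl)=O | starting material
13 | methyl 4-[(S)-4-benzyl-2-oxooxazolidin-3-yl]-4-oxobutanoate | COC(=O)CCC(=O)N1C(=O)OC[C@@H]1Cc1ccccc1 | intermediate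
14 | 3-allyl-4-hydroxy-5-methoxybenzaldehyde | C=CCc1cc(C=O)cc(OC)c1O | starting material
15 | 3-allyl-5-methoxy-4-(triisopropylsilyloxy)benzaldehyde | C=CCc1cc(C=O)cc(OC)c1O[Si](C(C)C)(C(C)C)C(C)C | intermediate
16 | (Z)-dibutylboron enolate of 13 | COC(=O)C/C=C(\OB(CCCC)CCCC)N1C(=O)OC[C@@H]1Cc1ccccc1 | intermediate
17 | methyl (3S,4S)-3-[(S)-4-benzyl-2-oxooxazolidine-3-carbonyl]-4-hydroxy-4-[3-allyl-5-methoxy-4-(triisopropylsilyloxy)phenyl]butanoate | C=CCc1cc([C@@H](O)[C@H](CC(=O)OC)C(=O)N2C(=O)OC[C@@H]2Cc2ccccc2)cc(OC)c1O[Si](C(C)C)(C(C)C)C(C)C | intermediate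
18 | MOM ether of 17 | C=CCc1cc([C@@H](OCOC)[C@H](CC(=O)OC)C(=O)N2C(=O)OC[C@@H]2Cc2ccccc2)cc(OC)c1O[Si](C(C)C)(C(C)C)C(C)C | intermediate
19 | methyl (3R,4S)-3-(hydroxymethyl)-4-(methoxymethoxy)-4-[3-allyl-5-methoxy-4-(triisopropylsilyloxy)phenyl]butanoate | C=CCc1cc([C@@H](OCOC)[C@H](CC(=O)OC)CO)cc(OC)c1O[Si](C(C)C)(C(C)C)C(C)C | intermediate
20 | (4R)-4-{(S)-[3-allyl-5-methoxy-4-(triisopropylsilyloxy)phenyl](methoxymethoxy)methyl}dihydrofuran-2(3H)-one | C=CCc1cc([C@@H](OCOC)[C@H]2COC(=O)C2)cc(OC)c1O[Si](C(C)C)(C(C)C)C(C)C | intermediate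
21 | silyl ketene acetal of 20 (2-trimethylsilyloxy-4,5-dihydrofuran) | C=CCc1cc([C@@H](OCOC)[C@H]2COC(O[Si](C)(C)C)=C2)cc(OC)c1O[Si](C(C)C)(C(C)C)C(C)C | intermediate
22 | alkoxymethyl oxocarbenium triflate from 21 | C=CCc1cc([C@@H]([O+]=C)[C@H]2COC(O[Si](C)(C)C)=C2)cc(OC)c1O[Si](C(C)C)(C(C)C)C(C)C.[O-]S(=O)(=O)C(F)(F)F | intermediate
23 | (1R,2S,5R)-2-[3-allyl-5-methoxy-4-(triisopropylsilyloxy)phenyl]-3,7-dioxabicyclo[3.3.0]octan-6-one | C=CCc1cc([C@H]2OC[C@H]3[C@@H]2COC3=O)cc(OC)c1O[Si](C(C)C)(C(C)C)C(C)C | intermediate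
24 | aryllithium from 10 | [Li]c1cc(OC)c2c(c1)[C@@H](CO[Si](C)(C)C(C)(C)C)[C@@H](c1ccc(O[Si](C(C)C)(C(C)C)C(C)C)c(OC)c1)O2 | intermediate
25 | hydroxy ketone: (2S,3R,4R)-2-ArB-3-(hydroxymethyl)-4-(ArC-carbonyl)tetrahydrofuran | C=CCc1cc([C@H]2OC[C@H](C(=O)c3cc(OC)c4c(c3)[C@@H](CO[Si](C)(C)C(C)(C)C)[C@@H](c3ccc(O[Si](C(C)C)(C(C)C)C(C)C)c(OC)c3)O4)[C@@H]2CO)cc(OC)c1O[Si](C(C)C)(C(C)C)C(C)C | intermediate
26 | diol: [(2S,3R,4R)-2-ArB-4-[hydroxy(ArC)methyl]tetrahydrofuran-3-yl]methanol, carbinol epimers | C=CCc1cc([C@H]2OC[C@H](C(O)c3cc(OC)c4c(c3)[C@@H](CO[Si](C)(C)C(C)(C)C)[C@@H](c3ccc(O[Si](C(C)C)(C(C)C)C(C)C)c(OC)c3)O4)[C@@H]2CO)cc(OC)c1O[Si](C(C)C)(C(C)C)C(C)C | intermediate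
27 | (1R,2S,5R,6S)-furofuran with allyl on ArB | C=CCc1cc([C@H]2OC[C@H]3[C@@H]2CO[C@@H]3c2cc(OC)c3c(c2)[C@@H](CO[Si](C)(C)C(C)(C)C)[C@@H](c2ccc(O[Si](C(C)C)(C(C)C)C(C)C)c(OC)c2)O3)cc(OC)c1O[Si](C(C)C)(C(C)C)C(C)C | intermediate
28 | vicinal diol from dihydroxylation of 27 | OCC(O)Cc1cc([C@H]2OC[C@H]3[C@@H]2CO[C@@H]3c2cc(OC)c3c(c2)[C@@H](CO[Si](C)(C)C(C)(C)C)[C@@H](c2ccc(O[Si](C(C)C)(C(C)C)C(C)C)c(OC)c2)O3)cc(OC)c1O[Si](C(C)C)(C(C)C)C(C)C | intermediate
29 | arylacetaldehyde | O=CCc1cc([C@H]2OC[C@H]3[C@@H]2CO[C@@H]3c2cc(OC)c3c(c2)[C@@H](CO[Si](C)(C)C(C)(C)C)[C@@H](c2ccc(O[Si](C(C)C)(C(C)C)C(C)C)c(OC)c2)O3)cc(OC)c1O[Si](C(C)C)(C(C)C)C(C)C | intermediate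
30 | arylacetic acid | OC(=O)Cc1cc([C@H]2OC[C@H]3[C@@H]2CO[C@@H]3c2cc(OC)c3c(c2)[C@@H](CO[Si](C)(C)C(C)(C)C)[C@@H](c2ccc(O[Si](C(C)C)(C(C)C)C(C)C)c(OC)c2)O3)cc(OC)c1O[Si](C(C)C)(C(C)C)C(C)C | intermediate
31 | (R)-4-benzyl-2-oxazolidinone | O=C1N[C@H](Cc2ccccc2)CO1 | starting material
32 | mixed pivalic anhydride of 30 | CC(C)(C)C(=O)OC(=O)Cc1cc([C@H]2OC[C@H]3[C@@H]2CO[C@@H]3c2cc(OC)c3c(c2)[C@@H](CO[Si](C)(C)C(C)(C)C)[C@@H](c2ccc(O[Si](C(C)C)(C(C)C)C(C)C)c(OC)c2)O3)cc(OC)c1O[Si](C(C)C)(C(C)C)C(C)C | intermediate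
33 | (R)-4-benzyl-3-(arylacetyl)oxazolidin-2-one | O=C(Cc1cc([C@H]2OC[C@H]3[C@@H]2CO[C@@H]3c2cc(OC)c3c(c2)[C@@H](CO[Si](C)(C)C(C)(C)C)[C@@H](c2ccc(O[Si](C(C)C)(C(C)C)C(C)C)c(OC)c2)O3)cc(OC)c1O[Si](C(C)C)(C(C)C)C(C)C)N1C(=O)OC[C@H]1Cc1ccccc1 | intermediate
34 | (Z)-dibutylboron enolate of 33 | CCCCB(CCCC)O/C(=C\c1cc([C@H]2OC[C@H]3[C@@H]2CO[C@@H]3c2cc(OC)c3c(c2)[C@@H](CO[Si](C)(C)C(C)(C)C)[C@@H](c2ccc(O[Si](C(C)C)(C(C)C)C(C)C)c(OC)c2)O3)cc(OC)c1O[Si](C(C)C)(C(C)C)C(C)C)N1C(=O)OC[C@H]1Cc1ccccc1 | intermediate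
35 | (2R,3R) Evans syn aldol adduct of 33 and 2 | COc1cc([C@H](O)[C@H](C(=O)N2C(=O)OC[C@H]2Cc2ccccc2)c2cc([C@H]3OC[C@H]4[C@@H]3CO[C@@H]4c3cc(OC)c4c(c3)[C@@H](CO[Si](C)(C)C(C)(C)C)[C@@H](c3ccc(O[Si](C(C)C)(C(C)C)C(C)C)c(OC)c3)O4)cc(OC)c2O[Si](C(C)C)(C(C)C)C(C)C)ccc1O[Si](C(C)C)(C(C)C)C(C)C | intermediate
36 | (1R,2S)-1,3-diol | COc1cc([C@H](O)[C@H](CO)c2cc([C@H]3OC[C@H]4[C@@H]3CO[C@@H]4c3cc(OC)c4c(c3)[C@@H](CO[Si](C)(C)C(C)(C)C)[C@@H](c3ccc(O[Si](C(C)C)(C(C)C)C(C)C)c(OC)c3)O4)cc(OC)c2O[Si](C(C)C)(C(C)C)C(C)C)ccc1O[Si](C(C)C)(C(C)C)C(C)C | intermediate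
37 | silyl-protected target: (S)-ketone with three aryl TIPS ethers and one primary TBS ether | COc1cc(C(=O)[C@H](CO)c2cc([C@H]3OC[C@H]4[C@@H]3CO[C@@H]4c3cc(OC)c4c(c3)[C@@H](CO[Si](C)(C)C(C)(C)C)[C@@H](c3ccc(O[Si](C(C)C)(C(C)C)C(C)C)c(OC)c3)O4)cc(OC)c2O[Si](C(C)C)(C(C)C)C(C)C)ccc1O[Si](C(C)C)(C(C)C)C(C)C | intermediate
38 | CNP0174045.1 | COc1cc(C(=O)[C@H](CO)c2cc([C@H]3OC[C@H]4[C@@H]3CO[C@@H]4c3cc(OC)c4c(c3)[C@@H](CO)[C@@H](c3ccc(O)c(OC)c3)O4)cc(OC)c2O)ccc1O | target

**Count.** Total: 23 steps. Longest linear sequence: 16 steps (1, 2, 4–8, then 15–23, from vanillin).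

**Steps most likely to fail**

Step 14. The MOM ether may ionise at the benzylic C2–O bond or lose MeOCH2+ (plain deprotection), or the oxocarbenium ion may be intercepted before C5 reaches it. The fallback sets out from 20: BCl3 (CH2Cl2, −78 °C) exchanges the methoxy group for chloride to give the chloromethyl ether F1. KHMDS (THF, −78 °C) then forms the lactone enolate, which closes ring A by intramolecular SN2 alkylation (5-exo-tet) and comes back to the route at 23.

Step 16. Capture of the benzylic cation may show poor facial selectivity (endo aryl), the acid may equilibrate the furofuran, or the cation may fragment and re-close the cis-dihydrobenzofuran through a quinone methide and scramble it to trans. The fallback sets out from 23 and 10 and bypasses steps 15 and 16. DIBAL-H reduces 23 to the lactol F2, and Ac2O/pyridine gives the lactol acetate F3. Aryllithium 24 from 10 is transmetallated with ZnBr2 to the arylzinc bromide F4. Under BF3·OEt2, F4 adds to the bicyclic oxocarbenium ion from F3 on its convex face (C-glycosylation-type arylation). This comes back to the route at 27 with the aryl group exo and without any cation conjugated to the dihydrobenzofuran.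

Step 22. The oxidant may also attack the primary alcohols, or dehydration, retro-aldol loss of formaldehyde and epimerisation of the α-aryl ketone centre may occur on the oxide surface. The fallback sets out from 36: TBSCl/imidazole at 0 °C silylates only the primary alcohol to give the mono-TBS ether F5. Dess–Martin periodinane/NaHCO3 oxidises the remaining benzylic alcohol to the ketone F6, and the buffered fluoride conditions of step 23 come back to the route at 38.

**Further compounds**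

F1 | step 14 | (4R)-4-{(S)-[3-allyl-5-methoxy-4-(triisopropylsilyloxy)phenyl](chloromethoxy)methyl}dihydrofuran-2(3H)-one | C=CCc1cc([C@@H](OCCl)[C@H]2COC(=O)C2)cc(OC)c1O[Si](C(C)C)(C(C)C)C(C)C
F2 | step 16 | lactol from 23 (anomer mixture) | C=CCc1cc([C@H]2OC[C@H]3[C@@H]2COC3O)cc(OC)c1O[Si](C(C)C)(C(C)C)C(C)C
F3 | step 16 | lactol acetate from F2 (anomer mixture) | C=CCc1cc([C@H]2OC[C@H]3[C@@H]2COC3OC(C)=O)cc(OC)c1O[Si](C(C)C)(C(C)C)C(C)C
F4 | step 16 | arylzinc bromide from 10 | Br[Zn]c1cc(OC)c2c(c1)[C@@H](CO[Si](C)(C)C(C)(C)C)[C@@H](c1ccc(O[Si](C(C)C)(C(C)C)C(C)C)c(OC)c1)O2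
F5 | step 22 | mono-TBS ether of diol 36 (primary alcohol silylated) | COc1cc([C@H](O)[C@H](CO[Si](C)(C)C(C)(C)C)c2cc([C@H]3OC[C@H]4[C@@H]3CO[C@@H]4c3cc(OC)c4c(c3)[C@@H](CO[Si](C)(C)C(C)(C)C)[C@@H](c3ccc(O[Si](C(C)C)(C(C)C)C(C)C)c(OC)c3)O4)cc(OC)c2O[Si](C(C)C)(C(C)C)C(C)C)ccc1O[Si](C(C)C)(C(C)C)C(C)C
F6 | step 22 | (S)-ketone from F5 | COc1cc(C(=O)[C@H](CO[Si](C)(C)C(C)(C)C)c2cc([C@H]3OC[C@H]4[C@@H]3CO[C@@H]4c3cc(OC)c4c(c3)[C@@H](CO[Si](C)(C)C(C)(C)C)[C@@H](c3ccc(O[Si](C(C)C)(C(C)C)C(C)C)c(OC)c3)O4)cc(OC)c2O[Si](C(C)C)(C(C)C)C(C)C)ccc1O[Si](C(C)C)(C(C)C)C(C)C
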